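**Plan**

- Retrosynthesis: after ester hydrolysis, the (1'E,3'E)-diene is cut at the C2'–C3' sp2–sp2 bond (Pd cross-coupling) into a chroman (E)-vinyl iodide and a C13 terminal alkyne from dihydro-β-ionone. The vinyl iodide goes back through the C2 aldehyde to a 2-(benzyloxymethyl)chroman-4-one.
- The pyran ring is then cut at C2–C3. C2 is an sp3 carbon on the ring oxygen O1; in the open-chain aryl sec-alkyl ether it carries a single tertiary C–H α to O1. With C4 raised temporarily to a ketone, a carbene at C3 (α-diazoketone from an ortho-acetyl group) sits 1,6 to that C–H, and the 1,5-position is O1 itself.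
- Forward order: Mitsunobu etherification, diazo transfer, dirhodium-catalysed 1,6 C–H insertion (closes the pyran ring, the only ring made; the benzene and cyclohexene rings are bought), one-pot hydrogenolysis of the helper C4 ketone and the benzyl group, oxidation, Takai iodo-olefination, carboalumination/Negishi coupling, saponification.
- Stereochemistry: C2 (R) stems from (R)-1-(benzyloxy)propan-2-ol, inverted once in the Mitsunobu step and then retained in the C–H insertion. The 1'E alkene comes from the Takai reaction and the 3'E alkene from syn-carbometalation of the alkyne; both are retained in the coupling.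

Key step: step 3

Assumption: chroman numbering is used (O1, quaternary C2, C3, benzylic C4) and side-chain carbons are counted C1' to C6' from C2; carbene C–H insertion at dirhodium is taken to occur with retention at carbon, as is general for this reaction type.

**Route**

Step 1
Reactants: 1 methyl 3-acetyl-4-hydroxybenzoate; 2 (2R)-1-(benzyloxy)propan-2-ol
Product: 3 methyl 3-acetyl-4-{[(2S)-1-(benzyloxy)propan-2-yl]oxy}benzoate
Conditions: PPh3, DIAD, THF, 0 °C to rt
Reagents that add atoms: none
Why: Mitsunobu etherification; the acidic, acyl- and ester-substituted phenol displaces the activated secondary alkoxyphosphonium by SN2 with clean inversion, so the (R)-carbinol becomes the (S)-aryl ether that carries the future C2–H.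

Step 2
Reactants: 3 methyl 3-acetyl-4-{[(2S)-1-(benzyloxy)propan-2-yl]oxy}benzoate
Product: 5 methyl 4-{[(2S)-1-(benzyloxy)propan-2-yl]oxy}-3-(2-diazoacetyl)benzoate, via trifluoroacetyl diketone 4 (not isolated)
Conditions: LiN(SiMe3)2, THF, −78 °C, then CF3CO2CH2CF3; aq. HCl work-up; crude 4 then MsN3, Et3N, H2O (1 equiv), MeCN, rt
Reagents that add atoms: 2,2,2-trifluoroethyl trifluoroacetate, FC(F)(F)C(=O)OCC(F)(F)F (trifluoroacetyl group of 4, lost again); methanesulfonyl azide, CS(=O)(=O)N=[N+]=[N-] (the two nitrogens of 5)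
Why: Danheiser detrifluoroacetylative diazo transfer, in which Claisen-type C-trifluoroacetylation of the kinetic lithium enolate activates the acetyl CH3 and Regitz diazo transfer to the 1,3-diketone then expels the trifluoroacetyl group; the ether stereocentre is not acidic and is untouched.

Step 3
Reactants: 5 methyl 4-{[(2S)-1-(benzyloxy)propan-2-yl]oxy}-3-(2-diazoacetyl)benzoate
Product: 6 methyl (2R)-2-[(benzyloxy)methyl]-2-methyl-4-oxo-3,4-dihydro-2H-chromene-6-carboxylate
Conditions: Rh2(OAc)4 (1 mol%), CH2Cl2, reflux, slow addition of 5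
Reagents that add atoms: none
Why: Rh2(OAc)4 decomposes the α-diazoketone with loss of N2 to an electrophilic, catalyst-bound carbene at C3, which inserts into the tertiary C2–H bond α to the ether oxygen through a concerted three-centre, hydride-transfer-like transition state, forming the C2–C3 bond. The closest known reaction type is the dirhodium-catalysed cyclisation of ortho-alkoxyaryl diazoketones to chroman-4-ones, together with the stereoretentive insertion of such carbenes into tertiary stereogenic C–H bonds. The pyran ring closes in the 1,6-insertion mode through a six-membered chair-like transition state, because the 1,5-position is the oxygen atom O1 and offers no C–H. The new quaternary stereocentre C2 is controlled by the substrate: insertion occurs with retention at carbon, so the (S)-ether gives the (R)-chromanone (the descriptor changes only because C3 outranks CH3 where H did not). The step needs site selectivity for the tertiary α-oxy C–H over 1,7-insertion into the OCH2 and CH3 groups and over oxonium ylide formation at O1. Ring size and the hydridic tertiary C–H secure the first, the low basicity of O1 (para ester, ortho acyl) the second, and slow addition suppresses carbene dimerisation.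

Step 4
Reactants: 6 methyl (2R)-2-[(benzyloxy)methyl]-2-methyl-4-oxo-3,4-dihydro-2H-chromene-6-carboxylate
Product: 7 methyl (2R)-2-(hydroxymethyl)-2-methyl-3,4-dihydro-2H-chromene-6-carboxylate
Conditions: H2 (4 atm), 10% Pd/C, MeOH, cat. HCl, rt
Reagents that add atoms: none
Why: Acid-promoted heterogeneous hydrogenolysis reduces the aryl ketone at C4 (benzylic, ortho to the donor O1) to CH2 and cleaves the benzyl ether in the same operation, removing the helper carbonyl and the protecting group; C2 is not benzylic and keeps its configuration.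

Step 5
Reactants: 7 methyl (2R)-2-(hydroxymethyl)-2-methyl-3,4-dihydro-2H-chromene-6-carboxylate
Product: 8 methyl (2R)-2-formyl-2-methyl-3,4-dihydro-2H-chromene-6-carboxylate
Conditions: Dess–Martin periodinane, CH2Cl2, rt
Reagents that add atoms: none
Why: Dess–Martin oxidation of the neopentyl-type primary alcohol to the aldehyde; the α-carbon is quaternary, so no epimerisation is possible.

Step 6
Reactants: 8 methyl (2R)-2-formyl-2-methyl-3,4-dihydro-2H-chromene-6-carboxylate
Product: 9 methyl (2R)-2-[(E)-2-iodoethenyl]-2-methyl-3,4-dihydro-2H-chromene-6-carboxylate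
Conditions: CrCl2, CHI3, THF/1,4-dioxane, 0 °C to rt
Reagents that add atoms: iodoform, IC(I)I (the CHI unit)
Why: Takai iodo-olefination; the geminal dichromium species from CHI3 and divalent chromium adds to the aldehyde and eliminates to the (E)-iodoalkene, E selectivity being favoured by the bulky quaternary α-carbon, and the ester is inert to the reagent.

Step 7
Reactants: 10 4-(2,6,6-trimethylcyclohex-1-en-1-yl)butan-2-one (dihydro-β-ionone)
Product: 12 2-(but-3-yn-1-yl)-1,3,3-trimethylcyclohex-1-ene, via enol phosphate 11 (not isolated)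
Conditions: LiN(iPr)2 (1.05 equiv), THF, −78 °C; ClP(O)(OEt)2, −78 °C to rt; then LiN(iPr)2 (2.3 equiv), −78 °C to rt; H2O
Reagents that add atoms: diethyl chlorophosphate, CCOP(=O)(Cl)OCC (phosphate group of 11, lost again)
Why: Methyl ketone to terminal alkyne conversion by enol phosphate elimination; kinetic deprotonation at CH3 gives the terminal enol phosphate and excess amide base effects E2 loss of diethyl phosphate, the acetylide formed protecting the alkyne from isomerisation until the quench.

Step 8
Reactants: 12 2-(but-3-yn-1-yl)-1,3,3-trimethylcyclohex-1-ene; 9 methyl (2R)-2-[(E)-2-iodoethenyl]-2-methyl-3,4-dihydro-2H-chromene-6-carboxylate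
Product: 15 methyl (2R)-2-methyl-2-[(1E,3E)-4-methyl-6-(2,6,6-trimethylcyclohex-1-en-1-yl)hexa-1,3-dien-1-yl]-3,4-dihydro-2H-chromene-6-carboxylate, via alkenylalane 13 (not isolated), via alkenylzinc chloride 14 (not isolated)
Conditions: Me3Al, Cp2ZrCl2, CH2Cl2, 0 °C to rt; volatiles removed; then ZnCl2, THF; 9, Pd(PPh3)4 (5 mol%), THF, rt
Reagents that add atoms: trimethylaluminium, C[Al](C)C (the C4' methyl group; AlMe2 of 13); zinc dichloride, Cl[Zn]Cl (ZnCl of 14 only)
Why: Negishi zirconium-catalysed carboalumination adds CH3–Al syn across the terminal alkyne with aluminium at the terminal carbon, fixing the 3'E trisubstituted alkene, and Pd-catalysed Negishi coupling of the derived alkenylzinc with the (E)-vinyl iodide proceeds with retention at both sp2 carbons; the tetrasubstituted ring alkene does not carbometalate and the ester tolerates the organozinc once excess Me3Al is removed.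

Step 9
Reactants: 15 methyl (2R)-2-methyl-2-[(1E,3E)-4-methyl-6-(2,6,6-trimethylcyclohex-1-en-1-yl)hexa-1,3-dien-1-yl]-3,4-dihydro-2H-chromene-6-carboxylate
Product: 16 (2R)-2-methyl-2-[(1E,3E)-4-methyl-6-(2,6,6-trimethylcyclohex-1-en-1-yl)hexa-1,3-dien-1-yl]-3,4-dihydro-2H-chromene-6-carboxylic acid (CNP0265961.1)
Conditions: LiOH, THF/MeOH/H2O, 40 °C; then 1 M HCl to pH 3–4, 0 °C
Reagents that add atoms: lithium hydroxide, [Li+].[OH-] (one oxygen of the carboxyl group)
Why: Saponification of the aryl methyl ester (BAc2) followed by cold, mild acidification; base leaves the diene and the acid-sensitive tertiary dienylic aryl ether at C2 untouched.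

**Compound list**

1 | methyl 3-acetyl-4-hydroxybenzoate | COC(=O)c1ccc(O)c(C(C)=O)c1 | starting material
2 | (2R)-1-(benzyloxy)propan-2-ol | C[C@@H](O)COCc1ccccc1 | starting material
3 | methyl 3-acetyl-4-{[(2S)-1-(benzyloxy)propan-2-yl]oxy}benzoate | C[C@H](Oc1ccc(C(=O)OC)cc1C(C)=O)COCc1ccccc1 | intermediate
4 | methyl 4-{[(2S)-1-(benzyloxy)propan-2-yl]oxy}-3-(4,4,4-trifluoro-3-oxobutanoyl)benzoate (not isolated) | C[C@H](Oc1ccc(C(=O)OC)cc1C(=O)CC(=O)C(F)(F)F)COCc1ccccc1 | intermediate
5 | methyl 4-{[(2S)-1-(benzyloxy)propan-2-yl]oxy}-3-(2-diazoacetyl)benzoate | C[C@H](Oc1ccc(C(=O)OC)cc1C(=O)C=[N+]=[N-])COCc1ccccc1 | intermediate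
6 | methyl (2R)-2-[(benzyloxy)methyl]-2-methyl-4-oxo-3,4-dihydro-2H-chromene-6-carboxylate | c1ccccc1COC[C@@]2(C)CC(=O)c3cc(C(=O)OC)ccc3O2 | intermediate
7 | methyl (2R)-2-(hydroxymethyl)-2-methyl-3,4-dihydro-2H-chromene-6-carboxylate | OC[C@@]2(C)CCc3cc(C(=O)OC)ccc3O2 | intermediate
8 | methyl (2R)-2-formyl-2-methyl-3,4-dihydro-2H-chromene-6-carboxylate | O=C[C@@]2(C)CCc3cc(C(=O)OC)ccc3O2 | intermediate
9 | methyl (2R)-2-[(E)-2-iodoethenyl]-2-methyl-3,4-dihydro-2H-chromene-6-carboxylate | I/C=C/[C@@]2(C)CCc3cc(C(=O)OC)ccc3O2 | intermediate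
10 | 4-(2,6,6-trimethylcyclohex-1-en-1-yl)butan-2-one (dihydro-β-ionone) | CC(=O)CCC1=C(C)CCCC1(C)C | starting material
11 | diethyl 4-(2,6,6-trimethylcyclohex-1-en-1-yl)but-1-en-2-yl phosphate (not isolated) | C=C(CCC1=C(C)CCCC1(C)C)OP(=O)(OCC)OCC | intermediate
12 | 2-(but-3-yn-1-yl)-1,3,3-trimethylcyclohex-1-ene | C#CCCC1=C(C)CCCC1(C)C | intermediate
13 | dimethyl[(1E)-2-methyl-4-(2,6,6-trimethylcyclohex-1-en-1-yl)but-1-en-1-yl]alane (not isolated) | C[Al](C)/C=C(\C)CCC1=C(C)CCCC1(C)C | intermediate
14 | chloro[(1E)-2-methyl-4-(2,6,6-trimethylcyclohex-1-en-1-yl)but-1-en-1-yl]zinc (not isolated) | Cl[Zn]/C=C(\C)CCC1=C(C)CCCC1(C)C | intermediate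
15 | methyl (2R)-2-methyl-2-[(1E,3E)-4-methyl-6-(2,6,6-trimethylcyclohex-1-en-1-yl)hexa-1,3-dien-1-yl]-3,4-dihydro-2H-chromene-6-carboxylate | CC1=C(CC/C(C)=C/C=C/[C@@]2(C)CCc3cc(C(=O)OC)ccc3O2)C(C)(C)CCC1 | intermediate
16 | (2R)-2-methyl-2-[(1E,3E)-4-methyl-6-(2,6,6-trimethylcyclohex-1-en-1-yl)hexa-1,3-dien-1-yl]-3,4-dihydro-2H-chromene-6-carboxylic acid | CC1=C(CC/C(C)=C/C=C/[C@@]2(C)CCc3cc(C(=O)O)ccc3O2)C(C)(C)CCC1 | target

**Step count**

Total steps: 9. Longest linear sequence: 8 (steps 1, 2, 3, 4, 5, 6, 8, 9); step 7 is a one-step branch.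

**Steps most likely to fail**

1. Step 3. The carbene may be diverted into oxonium ylide formation at O1 followed by a 1,2-shift, into 1,7-insertion next to the benzyl ether oxygen, or into dimerisation, because the tertiary C–H is inductively deactivated by the neighbouring CH2O group. Fallback (sets out from 1, returns at 7): the ring is closed instead at O1–C2 and the stereochemistry is obtained by resolution. Kabbe condensation of 1 with 1-(benzyloxy)propan-2-one (pyrrolidine, MeOH, reflux; enamine aldol, dehydration, oxa-Michael closure) should give racemic methyl 2-[(benzyloxy)methyl]-2-methyl-4-oxo-3,4-dihydro-2H-chromene-6-carboxylate F1. Hydrogenolysis as in step 4 should give racemic methyl 2-(hydroxymethyl)-2-methyl-3,4-dihydro-2H-chromene-6-carboxylate F2. Preparative chromatography on a chiral stationary phase would separate 7 from its enantiomer, methyl (2S)-2-(hydroxymethyl)-2-methyl-3,4-dihydro-2H-chromene-6-carboxylate F3, which is set aside.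

2. Step 8. Carbometalation may be incomplete or not regioselective, residual organoaluminium may attack the ester, and zerovalent palladium may reversibly ionise the tertiary allylic aryl ether at C2, eroding its configuration. Fallback (sets out from 10 and 8, returns at 15): the diene is made instead by olefination at C1'=C2' without palladium. Horner–Wadsworth–Emmons reaction of 10 (triethyl phosphonoacetate, NaH, THF; E isomer separated) should give ethyl (2E)-3-methyl-5-(2,6,6-trimethylcyclohex-1-en-1-yl)pent-2-enoate F4. Reduction (iBu2AlH, CH2Cl2, −78 °C) should give (2E)-3-methyl-5-(2,6,6-trimethylcyclohex-1-en-1-yl)pent-2-en-1-ol F5. Mitsunobu thioetherification (1-phenyl-1H-tetrazole-5-thiol, PPh3, DIAD) should give 5-{[(2E)-3-methyl-5-(2,6,6-trimethylcyclohex-1-en-1-yl)pent-2-en-1-yl]sulfanyl}-1-phenyl-1H-tetrazole F6. Oxidation (H2O2, (NH4)6Mo7O24, EtOH, 0 °C) should give 5-{[(2E)-3-methyl-5-(2,6,6-trimethylcyclohex-1-en-1-yl)pent-2-en-1-yl]sulfonyl}-1-phenyl-1H-tetrazole F7. Julia–Kocienski olefination of aldehyde 8 with F7 (KN(SiMe3)2, DME, −60 °C to rt) should then give 15 directly, so that step 6 is not needed.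

3. Step 4. Hydrogenolysis of the benzylic C–O bond may be incomplete, because the ester-bearing arene disfavours ionisation at C4, or the arene may be over-reduced under forcing conditions. Fallback (sets out from 6, returns at 7): the two reductions are separated and the carbonyl is removed by ionic hydrogenation, that is hydride transfer to the O1-stabilised benzylic cation, instead of surface hydrogenolysis. Et3SiH in CF3CO2H (rt to 50 °C) should give methyl (2R)-2-[(benzyloxy)methyl]-2-methyl-3,4-dihydro-2H-chromene-6-carboxylate F8. Neutral debenzylation (H2, 1 atm, 10% Pd/C, EtOAc, rt) should then give 7.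

**Further compounds**

F1 | step 3 | racemic methyl 2-[(benzyloxy)methyl]-2-methyl-4-oxo-3,4-dihydro-2H-chromene-6-carboxylate | COC(=O)c1ccc2OC(C)(COCc3ccccc3)CC(=O)c2c1
F2 | step 3 | racemic methyl 2-(hydroxymethyl)-2-methyl-3,4-dihydro-2H-chromene-6-carboxylate | COC(=O)c1ccc2OC(C)(CO)CCc2c1
F3 | step 3 | methyl (2S)-2-(hydroxymethyl)-2-methyl-3,4-dihydro-2H-chromene-6-carboxylate | OC[C@]2(C)CCc3cc(C(=O)OC)ccc3O2
F4 | step 8 | ethyl (2E)-3-methyl-5-(2,6,6-trimethylcyclohex-1-en-1-yl)pent-2-enoate | CC1=C(CC/C(C)=C/C(=O)OCC)C(C)(C)CCC1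
F5 | step 8 | (2E)-3-methyl-5-(2,6,6-trimethylcyclohex-1-en-1-yl)pent-2-en-1-ol | CC1=C(CC/C(C)=C/CO)C(C)(C)CCC1
F6 | step 8 | 5-{[(2E)-3-methyl-5-(2,6,6-trimethylcyclohex-1-en-1-yl)pent-2-en-1-yl]sulfanyl}-1-phenyl-1H-tetrazole | CC1=C(CC/C(C)=C/CSc2nnnn2-c2ccccc2)C(C)(C)CCC1
F7 | step 8 | 5-{[(2E)-3-methyl-5-(2,6,6-trimethylcyclohex-1-en-1-yl)pent-2-en-1-yl]sulfonyl}-1-phenyl-1H-tetrazole | CC1=C(CC/C(C)=C/CS(=O)(=O)c2nnnn2-c2ccccc2)C(C)(C)CCC1
F8 | step 4 | methyl (2R)-2-[(benzyloxy)methyl]-2-methyl-3,4-dihydro-2H-chromene-6-carboxylate | c1ccccc1COC[C@@]2(C)CCc3cc(C(=O)OC)ccc3O2
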